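the same everywhere: substrate 0.059 M
- larch: coupling partner 0.033 M; run made earlier
- ash: coupling partner 0.052 M; run made earlier
- cedar: coupling partner 0.059 M; run made earlier
- summer: coupling partner 0.0350 M; time 3.0 d
- dusk: coupling partner 0.0710 M; time 3.0 d

| run | time / h | substrate / % | target / % | isomer of the product / % | intermediate / % |
|---|---|---|---|---|---|
| larch | 4.00 | 90.9 | 1.6 | 0 | 8.1 |
| larch | 8.00 | 84.2 | 4.2 | 1.0 | 11.1 |
| larch | 15.0 | 74.7 | 8.2 | 2.2 | 13.1 |
| larch | 25.0 | 67.7 | 14.8 | 6.4 | 11.9 |
| larch | 48.0 | 58.4 | 22.5 | 12.6 | 6.8 |
| ash | 4.00 | 86.2 | 2.6 | 0.3 | 12.5 |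
| ash | 8.00 | 76.0 | 5.8 | 1.1 | 18.0 |
| ash | 15.0 | 64.9 | 12.9 | 4.6 | 18.9 |
| ash | 25.0 | 53.7 | 20.7 | 9.0 | 15.8 |
| ash | 48.0 | 40.5 | 31.2 | 18.3 | 9.7 |
| cedar | 10.0 | 68.5 | 8.8 | 1.8 | 21.8 |
| cedar | 20.0 | 54.1 | 18.8 | 7.6 | 19.6 |
| cedar | 30.0 | 44.9 | 27.0 | 13.3 | 16.0 |
| cedar | 40.0 | 38.9 | 30.4 | 17.1 | 13.2 |
| cedar | 48.0 | 34.9 | 33.9 | 19.8 | 9.9 |

(readings scatter by 0.5 percentage points)



* which of these there is most of at the end, counted by the substrate in it, summer (target / intermediate / isomer of the product / substrate)
* which of these there is most of at the end, counted by the substrate in it, dusk (target / intermediate / isomer of the product / substrate)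
* final amount of the leader among these, as a percentage of the substrate charged, in summer
* final amount of the leader among these, as a percentage of the substrate charged, in dusk

1. At late times a repeat should watch the target share, meaning target over target plus isomer of the product. I read it in the cedar run at 48.0 h as 0.631. The ash run gave 0.630 and the larch run 0.641. Cedar's share was still sinking, being 0.670 at 30.0 h, so I treated the exchange of target and isomer as close to its level and my share as slightly high.

2. I reckoned target in dusk as the share times the fraction of the charge that was neither substrate nor intermediate, so I asked what each number was worth.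

3. The gap in share between larch and cedar, on cedar's finished products, was worth 0.52 percentage points of target, which was small beside the next two.

4. Forgetting cedar's last intermediate, 9.9%, was worth 6.2 points.

5. Cedar's fall in substrate from 44.9% to 34.9% was worth 6.3 points, so substrate left had to be known as well as intermediate left.

6. In summer the coupling partner was the limiting reagent, at 0.593 of the substrate. Taking one partner per substrate, I estimated 40.7% of substrate without a partner and 37.4% of target with the partner fully used, so I called substrate the leader.

7. I assumed simple second-order loss, under which, with equal charges as in cedar, the reciprocal of the fraction left, minus one, grows steadily with time. I carried cedar's value to 3.0 d at its last pace and got 2.72. Integrating with each flask's ratio of partner to substrate gave an estimate of 50.6% substrate in summer and 18.6% in dusk. With cedar's intermediate, dusk's target came to 45.1%.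

8. The forecast gave substrate at 52% for summer and target at 46% for dusk, with “target is about 61% of the finished products”, close to my numbers but not on them.

9. Summer ended with substrate at 50.6%, and dusk with target at 43.8%.

    intermediate ⇌ target + released group (K = 0.350 M, k = 0.00130 min⁻¹)
    substrate + coupling partner ⇌ intermediate (K = 47.0 L mol⁻¹, k = 0.0140 L mol⁻¹ min⁻¹)
    2 substrate → homo dimer (k = 1.10 × 10⁻⁵ L mol⁻¹ min⁻¹)
    target ⇌ isomer of the product (K = 0.650, k = 0.00130 min⁻¹)

Dusk's share came to 0.616. In the neighbour of summer charged with 0.14 M of coupling partner, my share times what 3.38% substrate and 9.56% intermediate leave gives 54.9%, and that flask held 53.1% of target. Dusk's target stood above summer's mainly because of the difference in the charge of coupling partner: without that difference, target in dusk ended at 27.3% instead of 43.8%.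

The earlier runs and the new flask are simulated on assumed constants; the scatter is artificial.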